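The runs are simulated for an exercise; noise was put on by code.

**The task.** Two questions are asked below, and one clock serves both.

| flask | substrate | partner | remark | time |
|---|---|---|---|---|
| Friday's | 0.10 M | 0.080 M | run made earlier |  |
| Saturday's | 0.10 M | 0.24 M | run made earlier |  |
| spring | 0.10 M | 0.120 M |  | 6.0 min |
| midnight | 0.30 M | 0.120 M |  | 6.0 min |
| winter | 1.0 M | 0.120 M |  | 6.0 min |

- Friday's (time / s: target / %, substrate / %): 10.0: 0.7, 99.4; 20.0: 1.9, 98.3; 30.0: 2.4, 97.3; 50.0: 4.7, 95.4; 80.0: 6.3, 92.4
- Saturday's (time / s: target / %, substrate / %): 10.0: 2.9, 96.9; 20.0: 5.3, 94.4; 30.0: 7.9, 91.7; 50.0: 12.5, 87.1; 80.0: 18.5, 79.1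

(readings scatter by 0.3 percentage points)

- [target] at the end for spring, midnight, winter, in this order
- the shape of the row from first to last (rises, then falls / rises all the way / falls all the way / falls, then rises / hardly changes)

- the earlier runs were read with a standard deviation of 0.3 percentage points
- "hardly changes" means that all values lie within two and a half points (for a concentration: within two and a half percent of the largest)

**The clock.** Both earlier runs were charged with [substrate] at 0.10 M, so first order in substrate is assumed here, not read. Saturday's substrate at 80.0 s then gives 1.36 min at winter's charge as the partner clock: the pseudo-first-order lifetime of partner, one over the rate constant times [substrate]. Friday's reading gives 1.35 min. Midnight's clock is 4.55 min and spring's 13.6 min.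

**The ladder.** Saturday's balance falls short by 2.4 percentage points at 80.0 s. This reckoning takes that as target + substrate, two points per event, which gives a target clock that also shortens with [substrate]. Winter has the shortest partner clock. Its target clock of 1.03 min and its partner clock both lie inside 6.0 min, so this reckoning leaves 1.23% of the charge of partner, the limiting reagent, in winter at 6.0 min, and the target made there falls again. Midnight's target clock of 3.43 min and its partner clock lie inside 6.0 min, and this reckoning places that flask near the peak. Spring's target clock of 10.3 min and its partner clock both outlast 6.0 min, so target is still climbing there. This reckoning therefore expects a row that rises, then falls.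

**The forecast.** It gives 0.02 M, 0.042 M and 0.048 M, a row that rises all the way, on the reading “first-order decay of the target”. The two part at winter.

**The result.** Spring, midnight and winter end at 0.0277 M, 0.0432 M and 0.0163 M: the row rises, then falls. Winter at the asked time holds 1.63% target and 19.7% side product A, each unit of side product A counting as two in that percentage.

    substrate + by-product → side product B (k = 0.420 L mol⁻¹ min⁻¹)
    substrate + partner ⇌ target + by-product (K = 0.950, k = 0.710 L mol⁻¹ min⁻¹)
    substrate + target → side product A (k = 0.630 L mol⁻¹ min⁻¹)

**Clock again.** Winter's 6.0 min span 4.41 partner clocks, which reckons 1.23% of the partner charge left, and the flask holds 4.38%. Midnight's 6.0 min span 1.32 clocks of 4.55 min, which reckons 26.7%, and the flask holds 40.8%.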